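# Route to (2S)-5-hydroxy-2-(2-hydroxy-6-methoxyphenyl)-6,7,8-trimethoxychroman-4-one by a late benzannulation that builds ring B

## Analysis of the target

The target is a flavanone. Ring A is fully substituted (C5–OH, C6/C7/C8–OMe, C4a, C8a–O1), ring C is the dihydropyranone, and ring B is bonded through C1' to C2. C2 is the only stereocenter; with O1 > C1' > C3 > H the descriptor in the SMILES is S. The β-aryloxy ketone opens by retro-oxa-Michael reaction under base, which racemises C2. The O1–C2 bond is benzylic to a ring with two ortho oxygen donors, so strong acids can ionise it. The 5-OH is hydrogen-bonded to the C4 carbonyl, which makes it the one ring A oxygen that can be addressed selectively. The hard part is ring B: C1' is flanked by C2'–OH and C6'–OMe, so the arene is doubly ortho-substituted, sits on the stereocenter, and carries two oxygens that must be told apart. The plan reads ring B as a 2-alkyl-3-oxyphenol. C1' and one oxygen-bearing carbon come from an oxygenated alkyne already attached to C2, and the other four carbons and the second oxygen come from a vinylketene. Ring B is therefore built last and its two oxygens differ from the moment they form.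

## Retrosynthetic reasoning

**31 ⇒ 30 (O–CH3 at C5).** The 5-OH is released last from tetramethyl ether 30. It is the only methyl ether peri to the C4 carbonyl, so a chelating Lewis acid can pick it out. All earlier intermediates then carry four identical, inert methoxy groups on ring A.

**30 ⇒ 29 ⇒ 28 ⇒ 27 ⇒ 26 (adjustments on ring B and at C4).** The free ring B hydroxyl of 30 is unmasked from silyl ether 29. The C4 ketone of 29 comes from alcohol 28, and 28 from bis-silyl ether 27. The ring B methoxy group of 27 comes from methylation of the single free hydroxyl of phenol 26. C4 is carried as a silyl-protected carbinol because a ketone would not survive the acetylide and ynolate chemistry used earlier, and because the flavanone is base-labile. The carbonyl is restored only after every strongly basic step, so the C4 configuration is temporary. The ordering means the two ring B oxygens never need a desymmetrisation: one is a free OH and the other a silyl ether in 26.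

**26 ⇒ 18 + 21 (C1'–C2' and C5'–C6', ring B).** Locants refer to 26, where C2' carries the free hydroxyl and C6' the silyloxy group. In the target name the two locants are exchanged, because the silylated oxygen ends as the free OH. Ring B is cut into siloxyalkyne 18, which supplies C1' and C6', and cyclobutenone 21, which supplies C2'–C5' through vinylketene 22. The cut is made here because a 2-substituted resorcinol monoether is exactly what an oxygenated alkyne and a vinylketene give, with the alkyne substituent placed between the two oxygens. The forward cascade must be regioselective in the ketene–alkyne [2+2] and must leave the propargylic C2 stereocenter untouched. An O-methyl ynol ether would give the final pattern directly, but ynolates such as 17 react with alkylating agents at carbon, so a bulky silyl group on oxygen is the practical choice.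

**18 ⇒ 15 (O–C(sp)).** The silyloxy group is put on the terminal alkyne of 15 by oxidising acetylide 16 to ynolate 17 and silylating at oxygen. This uses the alkyne carbon that is already in place and adds no skeletal bond.

**15 ⇒ 14 ⇒ 12 (C4 oxidation level).** Silyl ether 15 comes from alcohol 14, and 14 from ketone 12 by reduction and loss of the alkyne silyl group. Reduction comes first so that the base-labile β-aryloxy ketone is never exposed to carbonate.

**12 ⇒ 8 + 9 (C2–C(sp), the stereocenter).** The alkynyl group is added to C2 of chromone 8 as the copper acetylide of 9, through pyrylium ion 10, under control of a chiral ligand. C2 is set on a flat, unhindered position, before the bulky ring B exists.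

**8 ⇒ 6 ⇒ 4 ⇒ 1 (ring C and the fifth ring A oxygen).** C2 of chromone 8 comes from a formamide acetal condensed onto the methyl ketone of 6 (enaminone 7), which closes O1–C2. The acetyl group of 6 is placed at the only free position of phenol 4. The phenol oxygen of 4 is put on symmetric 1 by ortho-lithiation, borylation and oxidation; the two free positions of 1 are equivalent.

**21 ⇒ 20 ⇒ 19.** Cyclobutenone 21 is made by dehydrobromination of 20, which comes from bromodecarboxylation of acid 19.

## Alternatives that were turned down

**Alternative 1:** Ring C is cut at C4a–C4, C4–C3 and O1–C2 into 2-iodo-3,4,5,6-tetramethoxyphenol A2, carbon monoxide and 1-(benzyloxy)-2-ethynyl-3-methoxybenzene A3. In the forward step, PdCl2(PPh3)2 with Et2NH under CO gives an acylpalladium species from A2 (oxidative addition of zerovalent palladium, CO insertion). This couples with A3 to an ynone, and the phenol adds 6-endo to give flavone A1.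
- For: it is the most convergent plan; the whole skeleton forms in one step, and ring B arrives with its oxygens already differentiated (benzyl against methyl). On step count to the skeleton it is clearly stronger than the chosen route.
- Against: A1 is achiral. The stereocenter would have to come from an enantioselective 1,4-reduction of C2=C3 to flavanone A4. The β-carbon carries a 2,6-disubstituted aryl group twisted out of conjugation and the carbonyl is crowded by 5-OMe; no dependable method covers that case, and over-reduction of the ketone competes. 5-exo closure to an aurone and slow oxidative addition into the electron-rich, hexasubstituted iodide add risk.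
- Comparison: the chosen route is longer, but it sets C2 by a catalytic addition to an unhindered chromone and only then builds the hindered arene.

**Alternative 2:** Ring C is cut at C2–C3. Rh2(PTTL)4 (dirhodium tetrakis[N-phthaloyl-tert-leucinate]), of the enantiomeric series that delivers the 2S product, decomposes diazoketone A6. The carbenoid at C3 inserts into one enantiotopic benzylic C–H of the O1–CH2–aryl ether and gives flavanone A5.
- For: ring closure and stereocenter come in one step at the ketone oxidation level, so there is no redox detour at C4. The C–H bond is activated by oxygen and by the donor arene. The isopropyl ether and the 5-OMe could fall together in one final Lewis-acid step. On redox economy and length it is stronger than the chosen route.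
- Against: the carbenoid is of the acceptor-only type and unselective. The ether oxygen sits 1,5 to the carbenoid carbon, so oxonium ylide formation followed by a Stevens 1,2-benzyl shift is expected to outrun the six-membered C–H insertion. Addition to the electron-rich ring B (Buchner reaction) also competes. Enantioselectivity for this insertion type is moderate at best.
- Comparison: the chosen route takes its stereocenter from a reaction class that is established for chromones, and its ring-forming step has no competing pathway that changes the skeleton.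

**Alternative 3:** Ring C is cut at O1–C8a. Pd(OAc)2 with a di-tert-butyl(biaryl)phosphine and Cs2CO3 (or CuI with 1,10-phenanthroline) couples the C2 hydroxyl of bromo diol A8 with the aryl bromide to give chromanol A7. A8 is the (1S,3S) diol, which is the anti isomer in the zigzag drawing and maps onto the 2,4-cis chromanol.
- For: both carbinol centers come from dependable acyclic methods (asymmetric aldol or ketone reduction, then 1,3-anti reduction). Ring B is bought with differentiated oxygens. Only the C2 hydroxyl can close a six-membered ring. On predictability of stereochemistry it is at least as strong as the chosen route.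
- Against: the bromide lies between a methoxy group and the branched side chain on a tetramethoxy ring, so oxidative addition is slow. The secondary benzylic alkoxide on palladium tends to undergo β-hydride elimination before C–O reductive elimination. The carbinol itself is shielded by the 2,6-disubstituted ring B. Oxidation, debenzylation and 5-O-demethylation still follow.
- Comparison: the length is similar. The chosen route avoids a metal-mediated closure at the most crowded pair of atoms and relies on a pericyclic cascade driven by strain release and aromatisation.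

Key step: step 10

Assumption: the antipode of the chiral ligand in step 4 is taken to be the one that delivers the 2S adduct; the sense of induction is fixed by the ligand and would be verified on 12.

## Steps

Step 1
Reactants: 1 1,2,3,4-tetramethoxybenzene
Product: 4 2,3,4,5-tetramethoxyphenol, via aryllithium 2 (not isolated), via arylboronate 3 (not isolated)
Conditions: n-BuLi, TMEDA, THF, 0 °C; B(OMe)3, −78 °C → rt; 30% H2O2, AcOH, 0 °C → rt
Reagents that add atoms: hydrogen peroxide, OO
Why: Directed ortho-lithiation at one of the two equivalent free positions, borylation and oxidative 1,2-aryl shift from boron to oxygen give the phenol; the symmetry of 1 makes the regiochemistry unambiguous.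

Step 2
Reactants: 4 2,3,4,5-tetramethoxyphenol
Product: 6 1-(2-hydroxy-3,4,5,6-tetramethoxyphenyl)ethan-1-one, via aryl acetate 5 (not isolated)
Conditions: Ac2O, BF3·OEt2, 70 °C; aq. NaOAc work-up
Reagents that add atoms: acetic anhydride, CC(=O)OC(C)=O
Why: O-Acetylation followed by BF3-promoted Fries rearrangement moves the acyl group to the only unsubstituted ring position, which is ortho to the phenol.

Step 3
Reactants: 6 1-(2-hydroxy-3,4,5,6-tetramethoxyphenyl)ethan-1-one
Product: 8 5,6,7,8-tetramethoxy-4H-chromen-4-one, via enaminone 7 (not isolated)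
Conditions: DMF-DMA, toluene, 100 °C; then conc. HCl, CH2Cl2, 40 °C
Reagents that add atoms: N,N-dimethylformamide dimethyl acetal, COC(OC)N(C)C
Why: Condensation of the methyl ketone with the formamide acetal gives enaminone 7; acid then promotes conjugate addition of the phenol and loss of dimethylamine (enaminone route to 2,3-unsubstituted chromones).

Step 4
Reactants: 8 5,6,7,8-tetramethoxy-4H-chromen-4-one; 9 ethynyltrimethylsilane
Product: 12 (S)-5,6,7,8-tetramethoxy-2-[(trimethylsilyl)ethynyl]chroman-4-one, via silyloxypyrylium triflate 10 (not isolated), via silyl enol ether 11 (not isolated)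
Conditions: TBSOTf, i-Pr2NEt, CuI (10 mol %), StackPhos (12 mol %), toluene, −40 °C; then 1 M HCl, THF, 0 °C
Reagents that add atoms: none
Why: TBSOTf turns the chromone into 4-silyloxybenzopyrylium ion 10, and the ligand-bound copper acetylide of 9 adds to C2 on the face left open by the ligand to give 11, which dilute acid hydrolyses to 12 (copper-catalysed enantioselective alkynylation of chromones). C2 is set here by the catalyst, and the acidic hydrolysis avoids retro-oxa-Michael racemisation.

Step 5
Reactants: 12 (S)-5,6,7,8-tetramethoxy-2-[(trimethylsilyl)ethynyl]chroman-4-one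
Product: 14 (2S,4S)-2-ethynyl-5,6,7,8-tetramethoxychroman-4-ol, via silylalkynyl alcohol 13 (not isolated)
Conditions: NaBH4, CeCl3·7H2O, MeOH, −40 °C; then K2CO3 (cat.), MeOH, rt
Reagents that add atoms: none
Why: Luche reduction delivers hydride axially to the half-chair that has the C2 substituent pseudo-equatorial, which should give the 2,4-cis alcohol; carbonate in methanol then removes the alkyne silyl group once the ketone is gone. The C4 center is erased in step 13, so any trans isomer converges on the same ketone.

Step 6
Reactants: 14 (2S,4S)-2-ethynyl-5,6,7,8-tetramethoxychroman-4-ol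
Product: 15 (2S,4S)-4-(tert-butyldimethylsilyloxy)-2-ethynyl-5,6,7,8-tetramethoxychroman
Conditions: TBSOTf, 2,6-lutidine, CH2Cl2, −78 → 0 °C
Reagents that add atoms: tert-butyldimethylsilyl trifluoromethanesulfonate, CC(C)(C)[Si](C)(C)OS(=O)(=O)C(F)(F)F
Why: A silyl triflate with a hindered pyridine base silylates the peri-hindered secondary benzylic alcohol at low temperature without ionising C4 (standard silyl ether formation).

Step 7
Reactants: 15 (2S,4S)-4-(tert-butyldimethylsilyloxy)-2-ethynyl-5,6,7,8-tetramethoxychroman
Product: 18 (2S,4S)-4-(tert-butyldimethylsilyloxy)-5,6,7,8-tetramethoxy-2-[(triisopropylsilyloxy)ethynyl]chroman, via lithium acetylide 16 (not isolated), via lithium ynolate 17 (not isolated)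
Conditions: n-BuLi, THF, −78 °C; LiOOt-Bu (from t-BuOOH, LiN(SiMe3)2, THF, −78 °C), −78 → 0 °C; TIPSOTf, −78 → 0 °C; Et3N-deactivated silica
Reagents that add atoms: tert-butyl hydroperoxide, CC(C)(C)OO; triisopropylsilyl trifluoromethanesulfonate, CC(C)[Si](OS(=O)(=O)C(F)(F)F)(C(C)C)C(C)C
Why: The acetylide attacks the peroxide oxygen and expels tert-butoxide to give ynolate 17, which the bulky silyl triflate traps at oxygen (known oxidation of lithium acetylides to ynolates with O-silylation). Ynolates with a heteroatom on the adjacent carbon are used routinely in ester homologation, so loss of the C2 aryloxy group is not expected at low temperature.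

Step 8
Reactants: 19 3-oxocyclobutane-1-carboxylic acid
Product: 20 3-bromocyclobutan-1-one
Conditions: HgO, Br2, MgSO4, CH2Cl2, reflux
Reagents that add atoms: bromine, BrBr
Why: Hunsdiecker-type bromodecarboxylation (Cristol–Firth modification): the mercury carboxylate gives an acyl hypobromite that loses CO2, and the cyclobutyl radical is brominated.

Step 9
Reactants: 20 3-bromocyclobutan-1-one
Product: 21 cyclobut-2-en-1-one
Conditions: n-Bu3N, rt; vacuum transfer into cold toluene
Reagents that add atoms: none
Why: The amine removes the acidic α-proton and bromide leaves from the β-carbon (E1cB dehydrohalogenation); the volatile enone is used as a cold solution because it polymerises when neat.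

Step 10
Reactants: 18 (2S,4S)-4-(tert-butyldimethylsilyloxy)-5,6,7,8-tetramethoxy-2-[(triisopropylsilyloxy)ethynyl]chroman; 21 cyclobut-2-en-1-one
Product: 26 (2S,4S)-4-(tert-butyldimethylsilyloxy)-2-[2-hydroxy-6-(triisopropylsilyloxy)phenyl]-5,6,7,8-tetramethoxychroman, via vinylketene 22 (not isolated), via vinylcyclobutenone 23 (not isolated), via dienylketene 24 (not isolated), via cyclohexadienone 25 (not isolated)
Conditions: 21 (3 equiv, in portions), toluene, 80 °C, sealed tube; then 110 °C
Reagents that add atoms: none
Why: Heating opens 21 by 4π electrocyclic ring opening to vinylketene 22. The siloxyalkyne is polarised by oxygen so that the carbon bearing the chromanyl group is nucleophilic; it adds to the ketene in a [2+2] cycloaddition in which that carbon bonds to the ketene carbonyl carbon and the silyloxy carbon to the ketene α-carbon, giving vinylcyclobutenone 23. A second, reversible 4π opening gives dienylketene 24, and ring B closes by thermal disrotatory 6π electrocyclisation of the isomer with the vinyl group cis to the ketene, followed by tautomerisation of dienone 25 to the phenol. Between the partners the new bonds are C1'–C2' and C5'–C6' (locants of 26); the former C1–C4 bond of 21 is broken and re-formed as C2'–C3'. This is the Danheiser benzannulation of a cyclobutenone with a siloxyalkyne, which is known to give 2-substituted resorcinol monosilyl ethers. No stereocenter is created, and C2 and C4 are spectators because every step is a neutral pericyclic process that never acidifies the propargylic C2–H. The step needs the regiochemistry of the [2+2], which the oxygen polarisation of the alkyne secures, and capture of 22 in competition with self-reaction of 21, which portionwise addition of excess 21 secures.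

Step 11
Reactants: 26 (2S,4S)-4-(tert-butyldimethylsilyloxy)-2-[2-hydroxy-6-(triisopropylsilyloxy)phenyl]-5,6,7,8-tetramethoxychroman
Product: 27 (2S,4S)-4-(tert-butyldimethylsilyloxy)-2-[2-methoxy-6-(triisopropylsilyloxy)phenyl]-5,6,7,8-tetramethoxychroman
Conditions: MeI, K2CO3, DMF, rt
Reagents that add atoms: iodomethane, CI
Why: Williamson methylation of the only free hydroxyl; the aryl triisopropylsilyl ether and the alkyl silyl ether are stable to carbonate in an aprotic solvent.

Step 12
Reactants: 27 (2S,4S)-4-(tert-butyldimethylsilyloxy)-2-[2-methoxy-6-(triisopropylsilyloxy)phenyl]-5,6,7,8-tetramethoxychroman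
Product: 28 (2S,4S)-2-[2-methoxy-6-(triisopropylsilyloxy)phenyl]-5,6,7,8-tetramethoxychroman-4-ol
Conditions: HF·pyridine, pyridine, THF, 0 °C → rt
Reagents that add atoms: none
Why: Under buffered acidic fluoride a secondary alkyl tert-butyldimethylsilyl ether is cleaved faster than the bulkier aryl triisopropylsilyl ether; the pyridine buffer keeps the medium too weakly acidic to ionise the electron-rich benzylic C4 position.

Step 13
Reactants: 28 (2S,4S)-2-[2-methoxy-6-(triisopropylsilyloxy)phenyl]-5,6,7,8-tetramethoxychroman-4-ol
Product: 29 (2S)-2-[2-methoxy-6-(triisopropylsilyloxy)phenyl]-5,6,7,8-tetramethoxychroman-4-one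
Conditions: Dess–Martin periodinane, NaHCO3, CH2Cl2, rt
Reagents that add atoms: none
Why: Dess–Martin oxidation of the secondary benzylic alcohol under buffered, near-neutral conditions; ring B has no free phenol at this stage and C2 is not exposed to base.

Step 14
Reactants: 29 (2S)-2-[2-methoxy-6-(triisopropylsilyloxy)phenyl]-5,6,7,8-tetramethoxychroman-4-one
Product: 30 (2S)-2-(2-hydroxy-6-methoxyphenyl)-5,6,7,8-tetramethoxychroman-4-one
Conditions: TBAF, AcOH (1:1), THF, 0 °C
Reagents that add atoms: none
Why: Fluoride cleaves the aryl O–Si bond; acetic acid protonates the phenoxide as it forms, so the flavanone does not open by retro-oxa-Michael reaction and C2 keeps its configuration.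

Step 15
Reactants: 30 (2S)-2-(2-hydroxy-6-methoxyphenyl)-5,6,7,8-tetramethoxychroman-4-one
Product: 31 (2S)-5-hydroxy-2-(2-hydroxy-6-methoxyphenyl)-6,7,8-trimethoxychroman-4-one
Conditions: BCl3 (1 M in CH2Cl2), CH2Cl2, −78 → 0 °C; aq. NaHCO3
Reagents that add atoms: none
Why: BCl3 binds the C4 carbonyl and the peri 5-methoxy oxygen in a six-membered chelate, and chloride removes the activated methyl group (chelation-directed demethylation of 5-methoxyflavanones). The other methyl ethers lack this activation at low temperature.

## Compound list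

1 | 1,2,3,4-tetramethoxybenzene | COc1ccc(OC)c(OC)c1OC | starting material
2 | (2,3,4,5-tetramethoxyphenyl)lithium | [Li]c1cc(OC)c(OC)c(OC)c1OC | intermediate
3 | dimethyl (2,3,4,5-tetramethoxyphenyl)boronate | COB(OC)c1cc(OC)c(OC)c(OC)c1OC | intermediate
4 | 2,3,4,5-tetramethoxyphenol | Oc1cc(OC)c(OC)c(OC)c1OC | intermediate
5 | 2,3,4,5-tetramethoxyphenyl acetate | CC(=O)Oc1cc(OC)c(OC)c(OC)c1OC | intermediate
6 | 1-(2-hydroxy-3,4,5,6-tetramethoxyphenyl)ethan-1-one | CC(=O)c1c(O)c(OC)c(OC)c(OC)c1OC | intermediate
7 | (E)-3-(dimethylamino)-1-(2-hydroxy-3,4,5,6-tetramethoxyphenyl)prop-2-en-1-one | CN(C)/C=C/C(=O)c1c(O)c(OC)c(OC)c(OC)c1OC | intermediate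
8 | 5,6,7,8-tetramethoxy-4H-chromen-4-one | O=c1ccoc2c(OC)c(OC)c(OC)c(OC)c12 | intermediate
9 | ethynyltrimethylsilane | C#C[Si](C)(C)C | starting material
10 | 4-(tert-butyldimethylsilyloxy)-5,6,7,8-tetramethoxychromenylium trifluoromethanesulfonate | CC(C)(C)[Si](C)(C)Oc1cc[o+]c2c(OC)c(OC)c(OC)c(OC)c12.[O-]S(=O)(=O)C(F)(F)F | intermediate
11 | (S)-4-(tert-butyldimethylsilyloxy)-5,6,7,8-tetramethoxy-2-[(trimethylsilyl)ethynyl]-2H-chromene | C[Si](C)(C)C#C[C@@H]1C=C(O[Si](C)(C)C(C)(C)C)c2c(OC)c(OC)c(OC)c(OC)c2O1 | intermediate
12 | (S)-5,6,7,8-tetramethoxy-2-[(trimethylsilyl)ethynyl]chroman-4-one | C[Si](C)(C)C#C[C@@H]1CC(=O)c2c(OC)c(OC)c(OC)c(OC)c2O1 | intermediate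
13 | (2S,4S)-5,6,7,8-tetramethoxy-2-[(trimethylsilyl)ethynyl]chroman-4-ol | C[Si](C)(C)C#C[C@@H]1C[C@H](O)c2c(OC)c(OC)c(OC)c(OC)c2O1 | intermediate
14 | (2S,4S)-2-ethynyl-5,6,7,8-tetramethoxychroman-4-ol | C#C[C@@H]1C[C@H](O)c2c(OC)c(OC)c(OC)c(OC)c2O1 | intermediate
15 | (2S,4S)-4-(tert-butyldimethylsilyloxy)-2-ethynyl-5,6,7,8-tetramethoxychroman | C#C[C@@H]1C[C@H](O[Si](C)(C)C(C)(C)C)c2c(OC)c(OC)c(OC)c(OC)c2O1 | intermediate
16 | lithium acetylide of 15 | [Li]C#C[C@@H]1C[C@H](O[Si](C)(C)C(C)(C)C)c2c(OC)c(OC)c(OC)c(OC)c2O1 | intermediate
17 | lithium ynolate, lithium 2-[(2S,4S)-4-(tert-butyldimethylsilyloxy)-5,6,7,8-tetramethoxychroman-2-yl]ethynolate | [Li]OC#C[C@@H]1C[C@H](O[Si](C)(C)C(C)(C)C)c2c(OC)c(OC)c(OC)c(OC)c2O1 | intermediate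
18 | (2S,4S)-4-(tert-butyldimethylsilyloxy)-5,6,7,8-tetramethoxy-2-[(triisopropylsilyloxy)ethynyl]chroman (2,4-cis) | CC(C)[Si](OC#C[C@@H]1C[C@H](O[Si](C)(C)C(C)(C)C)c2c(OC)c(OC)c(OC)c(OC)c2O1)(C(C)C)C(C)C | intermediate
19 | 3-oxocyclobutane-1-carboxylic acid | O=C1CC(C(=O)O)C1 | starting material
20 | 3-bromocyclobutan-1-one | O=C1CC(Br)C1 | intermediate
21 | cyclobut-2-en-1-one | O=C1C=CC1 | intermediate
22 | buta-1,3-dien-1-one (vinylketene) | C=CC=C=O | intermediate
23 | 2-[(2S,4S)-4-(tert-butyldimethylsilyloxy)-5,6,7,8-tetramethoxychroman-2-yl]-3-(triisopropylsilyloxy)-4-vinylcyclobut-2-en-1-one (mixture at the ring C4) | O=C1C(C=C)C(O[Si](C(C)C)(C(C)C)C(C)C)=C1[C@@H]1C[C@H](O[Si](C)(C)C(C)(C)C)c2c(OC)c(OC)c(OC)c(OC)c2O1 | intermediate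
24 | 2-[(2S,4S)-4-(tert-butyldimethylsilyloxy)-5,6,7,8-tetramethoxychroman-2-yl]-3-(triisopropylsilyloxy)hexa-1,3,5-trien-1-one, vinyl group cis to the ketene-bearing carbon | O=C=C([C@@H]1C[C@H](O[Si](C)(C)C(C)(C)C)c2c(OC)c(OC)c(OC)c(OC)c2O1)/C(O[Si](C(C)C)(C(C)C)C(C)C)=C\C=C | intermediate
25 | 2-[(2S,4S)-4-(tert-butyldimethylsilyloxy)-5,6,7,8-tetramethoxychroman-2-yl]-3-(triisopropylsilyloxy)cyclohexa-2,4-dien-1-one | O=C1CC=CC(O[Si](C(C)C)(C(C)C)C(C)C)=C1[C@@H]1C[C@H](O[Si](C)(C)C(C)(C)C)c2c(OC)c(OC)c(OC)c(OC)c2O1 | intermediate
26 | (2S,4S)-4-(tert-butyldimethylsilyloxy)-2-[2-hydroxy-6-(triisopropylsilyloxy)phenyl]-5,6,7,8-tetramethoxychroman (2,4-cis) | CC(C)[Si](Oc1cccc(O)c1[C@@H]1C[C@H](O[Si](C)(C)C(C)(C)C)c2c(OC)c(OC)c(OC)c(OC)c2O1)(C(C)C)C(C)C | intermediate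
27 | (2S,4S)-4-(tert-butyldimethylsilyloxy)-2-[2-methoxy-6-(triisopropylsilyloxy)phenyl]-5,6,7,8-tetramethoxychroman | CC(C)[Si](Oc1cccc(OC)c1[C@@H]1C[C@H](O[Si](C)(C)C(C)(C)C)c2c(OC)c(OC)c(OC)c(OC)c2O1)(C(C)C)C(C)C | intermediate
28 | (2S,4S)-2-[2-methoxy-6-(triisopropylsilyloxy)phenyl]-5,6,7,8-tetramethoxychroman-4-ol | CC(C)[Si](Oc1cccc(OC)c1[C@@H]1C[C@H](O)c2c(OC)c(OC)c(OC)c(OC)c2O1)(C(C)C)C(C)C | intermediate
29 | (2S)-2-[2-methoxy-6-(triisopropylsilyloxy)phenyl]-5,6,7,8-tetramethoxychroman-4-one | CC(C)[Si](Oc1cccc(OC)c1[C@@H]1CC(=O)c2c(OC)c(OC)c(OC)c(OC)c2O1)(C(C)C)C(C)C | intermediate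
30 | (2S)-2-(2-hydroxy-6-methoxyphenyl)-5,6,7,8-tetramethoxychroman-4-one | COc1cccc(O)c1[C@@H]1CC(=O)c2c(OC)c(OC)c(OC)c(OC)c2O1 | intermediate
31 | (2S)-5-hydroxy-2-(2-hydroxy-6-methoxyphenyl)-6,7,8-trimethoxychroman-4-one | COc1cccc(O)c1[C@@H]1CC(=O)c2c(O)c(OC)c(OC)c(OC)c2O1 | target

## Step count and least certain steps

Total: 15 steps. Longest linear sequence: 13 steps (steps 1–7 and 10–15); steps 8 and 9 form the two-step branch to 21.

**Step 10 (key step).** The most likely failure is self-reaction (dimerisation or polymerisation) of 21 outrunning its ring opening. Thermal loss of the labile silyloxyalkyne function at the temperature required, and acylation of the new phenol by excess ketene, are further risks. The fallback sets out from 18 and returns at 26. Vinylketene 22 is generated at room temperature by photochemical Wolff rearrangement instead of cyclobutenone opening. But-3-en-2-one is converted through its trifluoroacetylated enolate, 1,1,1-trifluorohex-5-ene-2,4-dione F1 (LiN(SiMe3)2, CF3CO2CH2CF3, THF, −78 °C), by deacylative diazo transfer (MsN3, Et3N) into 1-diazobut-3-en-2-one F2. Irradiation of F2 with 18 in CH2Cl2, followed by brief warming to 80 °C, takes the same cascade through 23, 24 and 25 to 26.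

**Step 4.** The tetramethoxy-stabilised pyrylium ion 10 is a weak electrophile and the 5-methoxy group crowds the silyloxy carbon, so low enantioselectivity is the main risk. The fallback sets out from 8 and returns at 14; it replaces asymmetric catalysis by resolution. The same addition without the chiral ligand gives racemic 5,6,7,8-tetramethoxy-2-[(trimethylsilyl)ethynyl]chroman-4-one F3. The conditions of step 5 give racemic cis-2-ethynyl-5,6,7,8-tetramethoxychroman-4-ol F4. Steglich esterification with (S)-2-methoxy-2-phenylacetic acid (DCC, DMAP) gives two diastereomeric esters, (2S,4S)-2-ethynyl-5,6,7,8-tetramethoxychroman-4-yl (S)-2-methoxy-2-phenylacetate F5 and (2R,4R)-2-ethynyl-5,6,7,8-tetramethoxychroman-4-yl (S)-2-methoxy-2-phenylacetate F6, which are separated by chromatography or crystallisation. Saponification of F5 (LiOH, THF/H2O) gives 14.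

**Step 7.** Oxygen transfer from the peroxide to the branched acetylide may be incomplete, which would leave 15 mixed with a product that does not tolerate long chromatography. The fallback sets out from 15 and returns at 18; it replaces direct oxidation by an isolable alkynyl ester. Acetylide 16 is treated with PhI(OCOPh)2 to give 2-[(2S,4S)-4-(tert-butyldimethylsilyloxy)-5,6,7,8-tetramethoxychroman-2-yl]ethynyl benzoate F7, which is purified. MeLi (2 equiv, THF, −78 °C) then cleaves the ester to ynolate 17, and TIPSOTf traps it as 18.

**Step 15.** The Lewis acid may ionise the O1–C2 bond, which is benzylic to the oxygen-rich ring B; that would racemise C2 through ring opening. Loss of a second methyl group is the other risk. The fallback sets out from 30 and returns at 31; it deactivates ring B before the Lewis acid is applied. Acetylation (Ac2O, pyridine) gives 3-methoxy-2-[(2S)-5,6,7,8-tetramethoxy-4-oxochroman-2-yl]phenyl acetate F8. BCl3 at −78 °C then gives 2-[(2S)-5-hydroxy-6,7,8-trimethoxy-4-oxochroman-2-yl]-3-methoxyphenyl acetate F9. The aryl acetate is removed under neutral conditions (NH4OAc, aq. MeOH, rt) to give 31.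

**Step 12.** Partial loss of the aryl silyl ether, or ionisation at C4 with elimination towards the 2H-chromene, may occur under acidic fluoride. The fallback sets out from 27 and returns at 30; it gives up the selective deprotection. TBAF (THF, rt) removes both silyl groups while no base-labile ketone is present and gives (2S,4S)-2-(2-hydroxy-6-methoxyphenyl)-5,6,7,8-tetramethoxychroman-4-ol F10. Activated MnO2 (CH2Cl2, rt) then oxidises the electron-rich benzylic alcohol in the presence of the phenol to give 30.

## Further compounds

F1 | step 10 | 1,1,1-trifluorohex-5-ene-2,4-dione | C=CC(=O)CC(=O)C(F)(F)F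
F2 | step 10 | 1-diazobut-3-en-2-one | C=CC(=O)C=[N+]=[N-]
F3 | step 4 | racemic 5,6,7,8-tetramethoxy-2-[(trimethylsilyl)ethynyl]chroman-4-one | C[Si](C)(C)C#CC1CC(=O)c2c(OC)c(OC)c(OC)c(OC)c2O1
F4 | step 4 | racemic cis-2-ethynyl-5,6,7,8-tetramethoxychroman-4-ol | C#C[C@@H]1C[C@H](O)c2c(OC)c(OC)c(OC)c(OC)c2O1.C#C[C@H]1C[C@@H](O)c2c(OC)c(OC)c(OC)c(OC)c2O1
F5 | step 4 | (2S,4S)-2-ethynyl-5,6,7,8-tetramethoxychroman-4-yl (S)-2-methoxy-2-phenylacetate | C#C[C@@H]1C[C@H](OC(=O)[C@@H](OC)c2ccccc2)c2c(OC)c(OC)c(OC)c(OC)c2O1
F6 | step 4 | (2R,4R)-2-ethynyl-5,6,7,8-tetramethoxychroman-4-yl (S)-2-methoxy-2-phenylacetate | C#C[C@H]1C[C@@H](OC(=O)[C@@H](OC)c2ccccc2)c2c(OC)c(OC)c(OC)c(OC)c2O1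
F7 | step 7 | 2-[(2S,4S)-4-(tert-butyldimethylsilyloxy)-5,6,7,8-tetramethoxychroman-2-yl]ethynyl benzoate | O=C(OC#C[C@@H]1C[C@H](O[Si](C)(C)C(C)(C)C)c2c(OC)c(OC)c(OC)c(OC)c2O1)c1ccccc1
F8 | step 15 | 3-methoxy-2-[(2S)-5,6,7,8-tetramethoxy-4-oxochroman-2-yl]phenyl acetate | COc1cccc(OC(C)=O)c1[C@@H]1CC(=O)c2c(OC)c(OC)c(OC)c(OC)c2O1
F9 | step 15 | 2-[(2S)-5-hydroxy-6,7,8-trimethoxy-4-oxochroman-2-yl]-3-methoxyphenyl acetate | COc1cccc(OC(C)=O)c1[C@@H]1CC(=O)c2c(O)c(OC)c(OC)c(OC)c2O1
F10 | step 12 | (2S,4S)-2-(2-hydroxy-6-methoxyphenyl)-5,6,7,8-tetramethoxychroman-4-ol | COc1cccc(O)c1[C@@H]1C[C@H](O)c2c(OC)c(OC)c(OC)c(OC)c2O1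
A1 | alternative 1 | 2-[2-(benzyloxy)-6-methoxyphenyl]-5,6,7,8-tetramethoxy-4H-chromen-4-one | COc1cccc(OCc3ccccc3)c1-c1cc(=O)c2c(OC)c(OC)c(OC)c(OC)c2o1
A2 | alternative 1 | 2-iodo-3,4,5,6-tetramethoxyphenol | Oc1c(I)c(OC)c(OC)c(OC)c1OC
A3 | alternative 1 | 1-(benzyloxy)-2-ethynyl-3-methoxybenzene | C#Cc1c(OC)cccc1OCc1ccccc1
A4 | alternative 1 | (2S)-2-[2-(benzyloxy)-6-methoxyphenyl]-5,6,7,8-tetramethoxychroman-4-one | COc1cccc(OCc3ccccc3)c1[C@@H]1CC(=O)c2c(OC)c(OC)c(OC)c(OC)c2O1
A5 | alternative 2 | (2S)-2-(2-isopropoxy-6-methoxyphenyl)-5,6,7,8-tetramethoxychroman-4-one | CC(C)Oc1cccc(OC)c1[C@@H]1CC(=O)c2c(OC)c(OC)c(OC)c(OC)c2O1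
A6 | alternative 2 | 2-diazo-1-{2-[(2-isopropoxy-6-methoxybenzyl)oxy]-3,4,5,6-tetramethoxyphenyl}ethan-1-one | [N-]=[N+]=CC(=O)c1c(OC)c(OC)c(OC)c(OC)c1OCc1c(OC)cccc1OC(C)C
A7 | alternative 3 | (2S,4S)-2-[2-(benzyloxy)-6-methoxyphenyl]-5,6,7,8-tetramethoxychroman-4-ol | COc1cccc(OCc3ccccc3)c1[C@@H]1C[C@H](O)c2c(OC)c(OC)c(OC)c(OC)c2O1
A8 | alternative 3 | (1S,3S)-3-[2-(benzyloxy)-6-methoxyphenyl]-1-(2-bromo-3,4,5,6-tetramethoxyphenyl)propane-1,3-diol | COc1cccc(OCc3ccccc3)c1[C@@H](O)C[C@H](O)c1c(Br)c(OC)c(OC)c(OC)c1OC
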